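## Structural features

The target is a trinor-eremophilane ester: a cis-4,5-dimethyl decalin core acylated at O3 with a C9 dienoic acid. The core is numbered biogenetically here: ring A = C1, C2, C3, C4, C5, C10 and ring B = C5, C6, C7, C8, C9, C10, with C1=C2 and C9=C10 forming a linear dienone with the C8 ketone. Ring A carries three contiguous stereocentres, the allylic ester carbon C3 (S), the methyl-bearing C4 (R) and the quaternary ring-fusion carbon C5 (R), and O3, the C4 methyl and the C5 methyl all lie on one face. The fourth ring stereocentre, the α-ketol carbon C7 (R), sits in ring B, 1,3 to C5 and trans to its methyl group. The acyl part is (2E,4E,6R)-6-hydroxy-6-methylocta-2,4-dienoic acid (C1' to C8'), whose only stereocentre, the tertiary carbinol C6', must distinguish methyl from ethyl. Fragile groups are the α-hydroxy ketone (enolisation, ketol shift), the doubly allylic C3–O bond, the dienoate and the ionisable tertiary dienyl carbinol. The real difficulty is the quaternary C5 between C4 and an sp2 C10, together with the all-cis C3/C4/C5 triad. The key step exploits the fact that C9=C10 is exocyclic to ring A and conjugated to C1=C2: this is the pattern left when a vinylallene (C3=C2–C1=C10=C9) adds as a diene across C4=C5, so both rings, the dienone and the triad can come from one cycloaddition of an open chain.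

## Logic of the disconnections

**37 to 36.** The O7–Si and O6'–Si bonds are cut last. The α-ketol and the tertiary dienyl carbinol are the most fragile functions and would interfere with acylation at O3. The gain is a single global unmasking. The forward step must be fluoride-based and non-basic, so that C7 does not enolise and C6' does not ionise.

**36 to 23 + 34.** The ester bond C1'(=O)–O3 is cut. This is the convergent joint and it separates the remote C6' stereocentre from the core. The forward step must acylate a hindered allylic alcohol at oxygen (no substitution at C3) without isomerising the dienoate.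

**23 to 22.** The O3–CH2Ar bond is cut. O3 has to pass through the key step as an enol ether oxygen, so it needs a group that survives amine base and heat and then leaves oxidatively. The forward step needs chemoselective benzylic oxidation beside a dienone and a silyl ether.

**22 to 21 to 20 (key).** The ring bonds C3–C4 and C5–C10 are cut together, and the allene of 21 is traced back to the skipped ynone 20. In one sentence: an intramolecular Diels–Alder reaction of the acyclic vinylallenyl ketone 21 closes rings A and B at once. The gain is from a bicycle with a quaternary carbon and three new stereocentres to an open chain with one stereocentre and two E double bonds. An intermolecular Diels–Alder reaction with a carbonyl-activated dienophile would place the diene oxygen next to the quaternary carbon (1,2), whereas the target has the 1,3 relationship; the tether overrides this. The forward step must keep O3 outside and both methyl groups endo, and it must choose one π-face under control of C7 through an equilibrating allene axis.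

**20 to 19 to 10 + 18.** The C8 carbonyl is taken back to a carbinol, then the sp–sp2 bond C1–C2 is cut. The E geometry of C2=C3 is thereby fixed in a small fragment before coupling. The forward steps need a geometry-retentive coupling and a buffered oxidation that spares the enol ether.

**18 to 16 to 11 + 12.** The C2–I bond and then the C2/C3 two-carbon unit with its O3–C3 bond are cut. The forward steps need a terminal, syn hydrometalation of an ynol ether and stereoretentive iodination.

**10 to 7 + 8, and 7 to 6 to 5 to 1 + 2.** The C8–C9 bond (propargylation of an aldehyde) and the C5–C6 bond (epoxide opening) are cut. C7 is bought as an epoxide carbon and the C4=C5 geometry is bought in the bromide. The forward steps need stereoretentive alkenyl-metal formation, attack at the unsubstituted epoxide carbon, and a propargyl rather than allenyl adduct.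

**34 to 33 to 31 + 32, and 31 to 30 to 28 to 27 to 24.** The C3'–C4' bond (Heck) is cut, then the tertiary allylic carbinol is traced to an epoxy alcohol and an E trisubstituted allylic alcohol. The alkene geometry encodes methyl versus ethyl at C6', so a reagent-controlled epoxidation sets the centre. The forward steps need E-selective carbometalation, enantioselective epoxidation, and a transposition in which the C6'–O bond is never broken.

## Other disconnections considered

**Alternative 1:** Cut C5–C6 and C9=C10 (Robinson annulation), the first plan that comes to mind. Forward, a ring A cyclohexanone already carrying O3 and both methyl groups would undergo Michael addition to a methyl vinyl ketone equivalent and aldol condensation to give octalone A1; C1=C2 and the C7 hydroxyl would follow by dehydrogenation and α'-hydroxylation. The chosen plan is preferred because here the ring A triad must exist before the annulation and is built in separate events. The quaternary C5 would be set by a Michael addition with only a substrate bias relative to the C4 methyl. After A1 two further oxidation-level changes remain, and the dehydrogenation must be steered towards C1 rather than C6.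

**Alternative 2:** Cut the C5–CH3 bond and reconnect the methyl to C10 (retro 1,2-shift, the eudesmane-to-eremophilane relationship). Forward, protonation of the C4=C5 olefin of trinor-eudesmane A2 would give the C5 cation, the C10 methyl would migrate suprafacially, and loss of H9 would give the C9=C10 enone. The chosen plan is preferred because A2 is itself a bicycle with a quaternary centre, so little simplicity is gained. The C3–O bond of A2 is allylic to the olefin that must be protonated and would ionise or eliminate under the same acid. C4 would be set by an uncontrolled protonation, and the cation has other exits.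

**Alternative 3:** Cut C1=C2 by ring-closing metathesis after building ring B first. Forward, trienone A3 (vinyl at C10, vinyl carbinol at C3) would close ring A with the second-generation Grubbs catalyst. The chosen plan is preferred because this closure creates no stereocentre. C3, C4 and the quaternary C5 of A3 would each need their own stereoselective C–C bond formation, so the hard part is moved, not solved, and the step count rises.

Key step: step 9

Assumption: compounds 1, 2, 8, 11, 12, 24 and 32 are taken as commercially available, 1 as the pure E isomer (methyl groups cis) and 2 as the R enantiomer.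

## Route

Step 1
Reactants: 1 (E)-2-bromobut-2-ene; 2 methyl (2R)-oxirane-2-carboxylate
Product: 5 methyl (2R,4E)-2-hydroxy-4-methylhex-4-enoate, via alkenyllithium 3 (not isolated), via alkenylmagnesium bromide 4 (not isolated)
Conditions: t-BuLi (2 equiv), Et2O, −78 °C; MgBr2·OEt2, −78 → −30 °C; CuI (10 mol%), 2, THF, −30 °C; aq. NH4Cl
Reagents that add atoms: none
Why: Bromine–lithium exchange on a vinyl bromide is stereoretentive, and copper-catalysed opening of a glycidic ester by an alkenyl Grignard reagent occurs at the unsubstituted epoxide carbon, so the future C7 (R) is bought untouched and the E alkene (C4/C5 methyl groups cis) is carried over.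

Step 2
Reactants: 5 methyl (2R,4E)-2-hydroxy-4-methylhex-4-enoate
Product: 6 methyl (2R,4E)-2-[(tert-butyldimethylsilyl)oxy]-4-methylhex-4-enoate
Conditions: TBSCl, imidazole, DMF, 23 °C
Reagents that add atoms: tert-butyldimethylsilyl chloride, CC(C)(C)[Si](C)(C)Cl
Why: Standard silylation of a secondary alcohol; the bulky silyloxy group later serves as the conformational control element at C7.

Step 3
Reactants: 6 methyl (2R,4E)-2-[(tert-butyldimethylsilyl)oxy]-4-methylhex-4-enoate
Product: 7 (2R,4E)-2-[(tert-butyldimethylsilyl)oxy]-4-methylhex-4-enal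
Conditions: i-Bu2AlH, CH2Cl2, −78 °C; aq. potassium sodium tartrate
Reagents that add atoms: none
Why: Partial reduction of an α-alkoxy ester; the tetrahedral aluminium hemiacetal is stable at −78 °C and releases the aldehyde only on work-up, and the aldehyde is used at once to avoid α-epimerisation.

Step 4
Reactants: 7 (2R,4E)-2-[(tert-butyldimethylsilyl)oxy]-4-methylhex-4-enal; 8 3-bromoprop-1-yne
Product: 10 (5R,7E)-5-[(tert-butyldimethylsilyl)oxy]-7-methylnon-7-en-1-yn-4-ol (both C4 epimers), via allenylzinc bromide 9 (not isolated)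
Conditions: Zn dust, THF, 0 → 23 °C; aq. NH4Cl
Reagents that add atoms: none
Why: Barbier propargylation: the allenylzinc reagent adds through its γ-carbon to give the homopropargylic alcohol; the new carbinol (future C8) needs no control because it is oxidised in step 8.

Step 5
Reactants: 11 (4-methoxyphenyl)methanol; 12 1,1,2-trichloroethene
Product: 16 1-[(ethynyloxy)methyl]-4-methoxybenzene, via dichloroethyne 13 (not isolated), via dichlorovinyl ether 14 (not isolated), via lithium alkoxyacetylide 15 (not isolated)
Conditions: KH, THF, 0 °C; 12, −50 → 23 °C; n-BuLi (2.4 equiv), −78 → −40 °C; MeOH, −78 °C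
Reagents that add atoms: none
Why: Established ynol ether synthesis: alkoxide-induced elimination–addition on trichloroethene gives 14 through 13, then dehydrochlorination and chlorine–lithium exchange give acetylide 15, which is protonated cold; 16 is kept cold and used directly.

Step 6
Reactants: 16 1-[(ethynyloxy)methyl]-4-methoxybenzene
Product: 18 1-({[(E)-2-iodoethenyl]oxy}methyl)-4-methoxybenzene, via alkenylzirconocene chloride 17 (not isolated)
Conditions: Cp2Zr(H)Cl, THF, 0 → 23 °C; I2, 0 °C
Reagents that add atoms: iodine (I2), II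
Why: Hydrozirconation is syn and places zirconium on the terminal carbon, and iodinolysis proceeds with retention, which fixes the E enol ether that becomes the outside O3 substituent of the diene.

Step 7
Reactants: 10 (5R,7E)-5-[(tert-butyldimethylsilyl)oxy]-7-methylnon-7-en-1-yn-4-ol (both C4 epimers); 18 1-({[(E)-2-iodoethenyl]oxy}methyl)-4-methoxybenzene
Product: 19 (1E,7R,9E)-7-[(tert-butyldimethylsilyl)oxy]-1-[(4-methoxybenzyl)oxy]-9-methylundeca-1,9-dien-3-yn-6-ol (both C6 epimers)
Conditions: PdCl2(PPh3)2 (3 mol%), CuI (5 mol%), Et3N, THF, 23 °C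
Reagents that add atoms: none
Why: Sonogashira coupling forms the C1–C2 bond with retention of the vinyl iodide geometry; the free hydroxyl and the silyl ether are tolerated, and the amine medium protects the enol ether.

Step 8
Reactants: 19 (1E,7R,9E)-7-[(tert-butyldimethylsilyl)oxy]-1-[(4-methoxybenzyl)oxy]-9-methylundeca-1,9-dien-3-yn-6-ol (both C6 epimers)
Product: 20 (1E,7R,9E)-7-[(tert-butyldimethylsilyl)oxy]-1-[(4-methoxybenzyl)oxy]-9-methylundeca-1,9-dien-3-yn-6-one
Conditions: Dess–Martin periodinane, NaHCO3, CH2Cl2, 0 °C
Reagents that add atoms: none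
Why: Dess–Martin oxidation of a homopropargylic alcohol gives the β,γ-alkynyl ketone under buffered, non-acidic conditions that spare the enol ether; both carbinol epimers converge and 20 is taken on crude.

Step 9
Reactants: 20 (1E,7R,9E)-7-[(tert-butyldimethylsilyl)oxy]-1-[(4-methoxybenzyl)oxy]-9-methylundeca-1,9-dien-3-yn-6-one
Product: 22 (3R,4aR,5R,6S)-3-[(tert-butyldimethylsilyl)oxy]-6-[(4-methoxybenzyl)oxy]-4a,5-dimethyl-4,4a,5,6-tetrahydronaphthalen-2(3H)-one, via vinylallenone 21 (not isolated)
Conditions: Et3N (0.5 equiv), BHT, toluene (0.01 M), 23 °C then 80 °C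
Reagents that add atoms: none
Why: Et3N equilibrates the β,γ-ynone 20 with the conjugated vinylallenone 21 through the common propargyl/allenyl enolate (C9–H removed, C1 protonated), a known amine-mediated ynone-to-allenone isomerisation, and 21 then undergoes a thermal intramolecular [4+2] cycloaddition of its C3=C2–C1=C10 diene with the C4=C5 alkene, the known intramolecular Diels–Alder reaction of vinylallenes. Ring A closes by the suprafacial [4+2] addition itself (bonds C3–C4 and C10–C5), and ring B closes as the six-membered tether ring through the same C10–C5 bond, the orthogonal allene π-bond remaining as the ring B enone C9=C10, so the 1,9-dien-8-one needs no later adjustment. Because C9=C10 lies inside the forming ring B, C6 can only take the exo position on C5 (small C9=C10···C5–C6 dihedral), which puts the C5 methyl and, through the E alkene, the C4 methyl endo; the cis C4/C5 relationship follows from suprafacial addition to the E alkene. The E enol ether oxygen is the outside substituent at C3, and outside and endo groups end up cis, so O3, the C4 methyl and the C5 methyl emerge on one face. The absolute sense is relayed from C7: the C8 substituent on the allene terminus stands above or below the diene plane, so each axial epimer of 21 can react on one π-face only, and the epimer that lets the C7 silyloxy group sit pseudo-equatorial in the chair-like forming ring B (trans to the pseudo-axial C5 methyl, no 1,3-diaxial CH3/OSi contact) should react faster. The selectivity needed is therefore π-facial, and it holds only if the axial epimers interconvert faster than they cycloadd (Curtin–Hammett), which reversible γ-deprotonation at C1 by Et3N should provide without touching the much less acidic C7–H. The unactivated trisubstituted dienophile is tolerated because vinylallenes are unusually reactive intramolecular dienes (no inside substituent at the allenic terminus, strain release at the sp carbon) and the donor oxygen raises the diene HOMO.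

Step 10
Reactants: 22 (3R,4aR,5R,6S)-3-[(tert-butyldimethylsilyl)oxy]-6-[(4-methoxybenzyl)oxy]-4a,5-dimethyl-4,4a,5,6-tetrahydronaphthalen-2(3H)-one
Product: 23 (3R,4aR,5R,6S)-3-[(tert-butyldimethylsilyl)oxy]-6-hydroxy-4a,5-dimethyl-4,4a,5,6-tetrahydronaphthalen-2(3H)-one
Conditions: DDQ, CH2Cl2/pH 7 buffer, 0 °C
Reagents that add atoms: none
Why: Oxidative cleavage of the 4-methoxybenzyl ether through the benzylic oxocarbenium ion; the C3–O bond is never broken, so the configuration at C3 is retained, and the silyl ether and dienone are inert.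

Step 11
Reactants: 24 but-1-yne
Product: 27 (E)-3-methylpent-2-en-1-ol, via alkenylalane 25 (not isolated), via lithium alkenylaluminate 26 (not isolated)
Conditions: Me3Al, Cp2ZrCl2 (20 mol%), CH2Cl2, 0 → 23 °C; n-BuLi, hexane/THF, 0 °C; (CH2O)n, 23 °C; aq. HCl
Reagents that add atoms: trimethylaluminium, C[Al](C)C; paraformaldehyde (as formaldehyde), C=O
Why: Zirconium-catalysed Negishi carboalumination is a syn addition with aluminium at the terminal carbon, and the C–Al bond is converted to C–C with retention, so the E alkene that encodes methyl versus ethyl at C6' is fixed here.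

Step 12
Reactants: 27 (E)-3-methylpent-2-en-1-ol
Product: 28 [(2R,3R)-3-ethyl-3-methyloxiran-2-yl]methanol
Conditions: Ti(OiPr)4 (5 mol%), D-(−)-diethyl tartrate (6 mol%), t-BuOOH, 4 Å MS, CH2Cl2, −20 °C
Reagents that add atoms: tert-butyl hydroperoxide, CC(C)(C)OO
Why: Sharpless asymmetric epoxidation; with D-(−)-tartrate an E 3,3-disubstituted allylic alcohol gives the (2R,3R) epoxide (geraniol-type substrate), and the quaternary epoxide carbon becomes C6'.

Step 13
Reactants: 28 [(2R,3R)-3-ethyl-3-methyloxiran-2-yl]methanol
Product: 30 (3R)-3-methylpent-1-en-3-ol, via epoxy iodide 29 (not isolated)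
Conditions: I2, PPh3, imidazole, THF, 0 °C; Zn dust, AcOH, 23 °C
Reagents that add atoms: none
Why: Appel iodination followed by zinc-induced reductive β-elimination opens the epoxide towards the tertiary alkoxide; the C–O bond at the quaternary carbon stays intact, so the tertiary allylic alcohol keeps the R configuration.

Step 14
Reactants: 30 (3R)-3-methylpent-1-en-3-ol
Product: 31 triethyl{[(3R)-3-methylpent-1-en-3-yl]oxy}silane
Conditions: Et3SiOTf, 2,6-lutidine, CH2Cl2, −78 → 0 °C
Reagents that add atoms: triethylsilyl trifluoromethanesulfonate, CC[Si](CC)(CC)OS(=O)(=O)C(F)(F)F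
Why: Silyl triflate silylation of a tertiary alcohol; it masks the ionisable carbinol and makes the volatile alcohol easy to handle.

Step 15
Reactants: 31 triethyl{[(3R)-3-methylpent-1-en-3-yl]oxy}silane; 32 ethyl (2E)-3-iodoprop-2-enoate
Product: 33 ethyl (2E,4E,6R)-6-methyl-6-[(triethylsilyl)oxy]octa-2,4-dienoate
Conditions: Pd(OAc)2 (5 mol%), Bu4NCl, K2CO3, DMF, 40 °C
Reagents that add atoms: none
Why: Heck reaction under Jeffery conditions: syn carbopalladation at the terminal alkene carbon and syn β-hydride elimination give the new E alkene, the iodoacrylate geometry is retained, and the quaternary carbinol carbon has no hydrogen to allow double-bond migration.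

Step 16
Reactants: 33 ethyl (2E,4E,6R)-6-methyl-6-[(triethylsilyl)oxy]octa-2,4-dienoate
Product: 34 (2E,4E,6R)-6-methyl-6-[(triethylsilyl)oxy]octa-2,4-dienoic acid
Conditions: LiOH·H2O, THF/MeOH/H2O, 23 °C; aq. HCl to pH 4, 0 °C
Reagents that add atoms: lithium hydroxide (hydroxide oxygen), [Li+].[OH-]
Why: Saponification by acyl–oxygen cleavage; a tertiary triethylsilyl ether withstands aqueous LiOH and a brief, cold, mildly acidic work-up.

Step 17
Reactants: 34 (2E,4E,6R)-6-methyl-6-[(triethylsilyl)oxy]octa-2,4-dienoic acid; 23 (3R,4aR,5R,6S)-3-[(tert-butyldimethylsilyl)oxy]-6-hydroxy-4a,5-dimethyl-4,4a,5,6-tetrahydronaphthalen-2(3H)-one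
Product: 36 (1R,2S,7R,8aR)-7-[(tert-butyldimethylsilyl)oxy]-1,8a-dimethyl-6-oxo-1,2,6,7,8,8a-hexahydronaphthalen-2-yl (2E,4E,6R)-6-methyl-6-[(triethylsilyl)oxy]octa-2,4-dienoate, via mixed anhydride 35 (not isolated)
Conditions: 2,4,6-trichlorobenzoyl chloride, Et3N, toluene, 23 °C; 23, DMAP, toluene, 23 → 40 °C
Reagents that add atoms: none
Why: Yamaguchi esterification: the mixed anhydride is attacked regioselectively at the dienoyl carbonyl by the DMAP-activated alcohol; acylation occurs at oxygen, so C3 keeps its configuration.

Step 18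
Reactants: 36 (1R,2S,7R,8aR)-7-[(tert-butyldimethylsilyl)oxy]-1,8a-dimethyl-6-oxo-1,2,6,7,8,8a-hexahydronaphthalen-2-yl (2E,4E,6R)-6-methyl-6-[(triethylsilyl)oxy]octa-2,4-dienoate
Product: 37 (1R,2S,7R,8aR)-7-hydroxy-1,8a-dimethyl-6-oxo-1,2,6,7,8,8a-hexahydronaphthalen-2-yl (2E,4E,6R)-6-hydroxy-6-methylocta-2,4-dienoate
Conditions: HF·pyridine, pyridine, THF, 0 → 23 °C
Reagents that add atoms: none
Why: Fluoride cleaves both Si–O bonds under buffered, weakly acidic conditions that neither enolise C7 nor ionise the tertiary dienyl carbinol, and no stereocentre is touched.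

## Compound list

1 | (E)-2-bromobut-2-ene | C/C=C(/Br)C | starting material
2 | methyl (2R)-oxirane-2-carboxylate | COC(=O)[C@H]1CO1 | starting material
3 | (Z)-but-2-en-2-yllithium (methyl groups cis) | C/C=C(/[Li])C | intermediate (not isolated)
4 | (E)-but-2-en-2-ylmagnesium bromide (methyl groups cis) | C/C=C(/[Mg]Br)C | intermediate (not isolated)
5 | methyl (2R,4E)-2-hydroxy-4-methylhex-4-enoate | COC(=O)[C@H](O)C/C(C)=C/C | intermediate
6 | methyl (2R,4E)-2-[(tert-butyldimethylsilyl)oxy]-4-methylhex-4-enoate | COC(=O)[C@H](O[Si](C)(C)C(C)(C)C)C/C(C)=C/C | intermediate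
7 | (2R,4E)-2-[(tert-butyldimethylsilyl)oxy]-4-methylhex-4-enal | O=C[C@H](O[Si](C)(C)C(C)(C)C)C/C(C)=C/C | intermediate
8 | 3-bromoprop-1-yne | C#CCBr | starting material
9 | bromo(propa-1,2-dien-1-yl)zinc | C=C=C[Zn]Br | intermediate (not isolated)
10 | (5R,7E)-5-[(tert-butyldimethylsilyl)oxy]-7-methylnon-7-en-1-yn-4-ol (both C4 epimers) | C#CCC(O)[C@H](O[Si](C)(C)C(C)(C)C)C/C(C)=C/C | intermediate
11 | (4-methoxyphenyl)methanol | COc1ccc(CO)cc1 | starting material
12 | 1,1,2-trichloroethene | ClC=C(Cl)Cl | starting material
13 | dichloroethyne | ClC#CCl | intermediate (not isolated)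
14 | 1-({[(E)-1,2-dichloroethenyl]oxy}methyl)-4-methoxybenzene | COc1ccc(CO/C(Cl)=C\Cl)cc1 | intermediate (not isolated)
15 | lithium 2-[(4-methoxybenzyl)oxy]ethynide | COc1ccc(COC#C[Li])cc1 | intermediate (not isolated)
16 | 1-[(ethynyloxy)methyl]-4-methoxybenzene | COc1ccc(COC#C)cc1 | intermediate
17 | chloridobis(cyclopentadienyl){(E)-2-[(4-methoxybenzyl)oxy]ethenyl}zirconium (rings drawn sigma-bonded) | COc1ccc(CO/C=C/[Zr](Cl)(C2C=CC=C2)C2C=CC=C2)cc1 | intermediate (not isolated)
18 | 1-({[(E)-2-iodoethenyl]oxy}methyl)-4-methoxybenzene | COc1ccc(CO/C=C/I)cc1 | intermediate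
19 | (1E,7R,9E)-7-[(tert-butyldimethylsilyl)oxy]-1-[(4-methoxybenzyl)oxy]-9-methylundeca-1,9-dien-3-yn-6-ol (both C6 epimers) | COc1ccc(CO/C=C/C#CCC(O)[C@H](O[Si](C)(C)C(C)(C)C)C/C(C)=C/C)cc1 | intermediate
20 | (1E,7R,9E)-7-[(tert-butyldimethylsilyl)oxy]-1-[(4-methoxybenzyl)oxy]-9-methylundeca-1,9-dien-3-yn-6-one | COc1ccc(CO/C=C/C#CCC(=O)[C@H](O[Si](C)(C)C(C)(C)C)C/C(C)=C/C)cc1 | intermediate
21 | (1E,7R,9E)-7-[(tert-butyldimethylsilyl)oxy]-1-[(4-methoxybenzyl)oxy]-9-methylundeca-1,3,4,9-tetraen-6-one (both allene-axis epimers, interconverting) | COc1ccc(CO/C=C/C=C=CC(=O)[C@H](O[Si](C)(C)C(C)(C)C)C/C(C)=C/C)cc1 | intermediate (not isolated)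
22 | (3R,4aR,5R,6S)-3-[(tert-butyldimethylsilyl)oxy]-6-[(4-methoxybenzyl)oxy]-4a,5-dimethyl-4,4a,5,6-tetrahydronaphthalen-2(3H)-one | COc1ccc(CO[C@H]2C=CC3=CC(=O)[C@H](O[Si](C)(C)C(C)(C)C)C[C@]3(C)[C@H]2C)cc1 | intermediate
23 | (3R,4aR,5R,6S)-3-[(tert-butyldimethylsilyl)oxy]-6-hydroxy-4a,5-dimethyl-4,4a,5,6-tetrahydronaphthalen-2(3H)-one | O[C@H]1C=CC2=CC(=O)[C@H](O[Si](C)(C)C(C)(C)C)C[C@]2(C)[C@H]1C | intermediate
24 | but-1-yne | CCC#C | starting material
25 | dimethyl[(E)-2-methylbut-1-en-1-yl]alumane | C[Al](C)/C=C(\C)CC | intermediate (not isolated)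
26 | lithium butyl(dimethyl)[(E)-2-methylbut-1-en-1-yl]aluminate | [Li+].CCCC[Al-](C)(C)/C=C(\C)CC | intermediate (not isolated)
27 | (E)-3-methylpent-2-en-1-ol | CC/C(C)=C/CO | intermediate
28 | [(2R,3R)-3-ethyl-3-methyloxiran-2-yl]methanol | CC[C@@]1(C)O[C@@H]1CO | intermediate
29 | (2R,3S)-2-ethyl-3-(iodomethyl)-2-methyloxirane | CC[C@@]1(C)O[C@@H]1CI | intermediate (not isolated)
30 | (3R)-3-methylpent-1-en-3-ol | CC[C@@](C)(O)C=C | intermediate
31 | triethyl{[(3R)-3-methylpent-1-en-3-yl]oxy}silane | CC[C@@](C)(O[Si](CC)(CC)CC)C=C | intermediate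
32 | ethyl (2E)-3-iodoprop-2-enoate | CCOC(=O)/C=C/I | starting material
33 | ethyl (2E,4E,6R)-6-methyl-6-[(triethylsilyl)oxy]octa-2,4-dienoate | CC[C@@](C)(O[Si](CC)(CC)CC)/C=C/C=C/C(=O)OCC | intermediate
34 | (2E,4E,6R)-6-methyl-6-[(triethylsilyl)oxy]octa-2,4-dienoic acid | CC[C@@](C)(O[Si](CC)(CC)CC)/C=C/C=C/C(=O)O | intermediate
35 | (2E,4E,6R)-6-methyl-6-[(triethylsilyl)oxy]octa-2,4-dienoic 2,4,6-trichlorobenzoic anhydride | CC[C@@](C)(O[Si](CC)(CC)CC)/C=C/C=C/C(=O)OC(=O)c1c(Cl)cc(Cl)cc1Cl | intermediate (not isolated)
36 | (1R,2S,7R,8aR)-7-[(tert-butyldimethylsilyl)oxy]-1,8a-dimethyl-6-oxo-1,2,6,7,8,8a-hexahydronaphthalen-2-yl (2E,4E,6R)-6-methyl-6-[(triethylsilyl)oxy]octa-2,4-dienoate | CC[C@@](C)(O[Si](CC)(CC)CC)/C=C/C=C/C(=O)O[C@H]1C=CC2=CC(=O)[C@H](O[Si](C)(C)C(C)(C)C)C[C@]2(C)[C@H]1C | intermediate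
37 | (1R,2S,7R,8aR)-7-hydroxy-1,8a-dimethyl-6-oxo-1,2,6,7,8,8a-hexahydronaphthalen-2-yl (2E,4E,6R)-6-hydroxy-6-methylocta-2,4-dienoate | CC[C@@](C)(O)/C=C/C=C/C(=O)O[C@H]1C=CC2=CC(=O)[C@H](O)C[C@]2(C)[C@H]1C | target

## Step count and least certain steps

Total: 18 steps. Longest linear sequence: 10 steps (steps 1, 2, 3, 4, 7, 8, 9, 10, 17, 18).

**Step 9 (key step).** The most likely failure is loss of π-facial control: if the allene axis of 21 does not equilibrate faster than the cycloaddition, each axial epimer reacts on its own face and the C7 relay is lost. A second risk is that the slow addition to the unactivated trisubstituted alkene lets 21 drain through ene, [2+2] or oligomerisation paths of the electrophilic allenone. The fallback uses a conventional diene and adds C9=C10 afterwards; it sets out from 10 and 18 and returns at 22. Hydrozirconation of 10 with Cp2Zr(H)Cl, transmetalation with ZnCl2 and Negishi coupling with 18 under Pd(PPh3)4 would give (1E,3E,7R,9E)-7-[(tert-butyldimethylsilyl)oxy]-1-[(4-methoxybenzyl)oxy]-9-methylundeca-1,3,9-trien-6-ol F1. A thermal intramolecular Diels–Alder reaction (toluene, BHT, 180 °C) would give 3-[(tert-butyldimethylsilyl)oxy]-6-[(4-methoxybenzyl)oxy]-4a,5-dimethyl-1,2,3,4,4a,5,6,8a-octahydronaphthalen-2-ol F2. Dess–Martin oxidation would give the corresponding 3,4,4a,5,6,8a-hexahydronaphthalen-2(1H)-one F3. LiN(SiMe3)2/Me3SiCl would give its C8–C9 trimethylsilyl enol ether F4, and Saegusa–Ito oxidation with Pd(OAc)2 would install C9=C10 to reach 22. In this variant the tether orientation is no longer enforced, so F2 may need chromatographic separation.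

**Step 5.** The 4-methoxybenzyl ynol ether 16 may be lost by sigmatropic rearrangement to a ketene on warming or by benzylic metalation during the n-BuLi stage, and 16 and 18 are acid-labile on handling. The fallback uses boron as an oxygen surrogate and introduces O3 after the cycloaddition; it sets out from 10 and returns at 23, bypassing steps 5, 6, 7 and 10. Sonogashira coupling of 10 with commercial trans-2-bromovinylboronic acid MIDA ester would give 2-[(1E,7R,9E)-7-[(tert-butyldimethylsilyl)oxy]-6-hydroxy-9-methylundeca-1,9-dien-3-yn-1-yl]-6-methyl-1,3,6,2-dioxazaborocane-4,8-dione F5. Dess–Martin oxidation would give the 6-oxo compound F6. The Et3N/heat cascade of step 9 would give, through the boryl vinylallenone F7, the bicyclic allylic boronate F8 with boron outside on the diene and hence cis to both methyl groups. NaBO3·4H2O in THF/H2O (cage hydrolysis and C–B oxidation with retention) would give 23.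

**Step 15.** Migratory insertion into the hindered allylic silyl ether may be sluggish, with desilylation or geometric erosion of the iodoacrylate under the basic conditions. The fallback builds the diene by olefination; it sets out from 31 and returns at 33. Ozonolysis of 31 (O3, CH2Cl2, −78 °C; PPh3) would give (2R)-2-methyl-2-[(triethylsilyl)oxy]butanal F9, and a Horner–Wadsworth–Emmons reaction with triethyl 4-phosphonocrotonate (LiN(SiMe3)2, THF, −78 → 0 °C) would give 33.

**Step 17.** Acylation of the C3 hydroxyl may be slow because it is flanked by the C4 methyl and syn to the C5 methyl, and prolonged exposure of the activated dienoate to DMAP invites geometric scrambling by reversible conjugate addition. The fallback assembles the dienoate on the core; it sets out from 23 and 31 and returns at 36. Acylation of 23 with diethylphosphonoacetic acid (DCC, CH2Cl2), which reacts through a small ketene-like acylating species, would give (1R,2S,7R,8aR)-7-[(tert-butyldimethylsilyl)oxy]-1,8a-dimethyl-6-oxo-1,2,6,7,8,8a-hexahydronaphthalen-2-yl 2-(diethoxyphosphoryl)acetate F10. Masamune–Roush olefination (LiCl, DBU, MeCN) with (2E,4R)-4-methyl-4-[(triethylsilyl)oxy]hex-2-enal F11, itself made from 31 through F9 and (triphenylphosphoranylidene)acetaldehyde, would give 36.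

## Further compounds

F1 | step 9 | (1E,3E,7R,9E)-7-[(tert-butyldimethylsilyl)oxy]-1-[(4-methoxybenzyl)oxy]-9-methylundeca-1,3,9-trien-6-ol (both C6 epimers) | COc1ccc(CO/C=C/C=C/CC(O)[C@H](O[Si](C)(C)C(C)(C)C)C/C(C)=C/C)cc1
F2 | step 9 | 3-[(tert-butyldimethylsilyl)oxy]-6-[(4-methoxybenzyl)oxy]-4a,5-dimethyl-1,2,3,4,4a,5,6,8a-octahydronaphthalen-2-ol (C3, C4a, C5, C6 as in 22; C2 and C8a as formed) | COc1ccc(CO[C@H]2C=CC3CC(O)[C@H](O[Si](C)(C)C(C)(C)C)C[C@]3(C)[C@H]2C)cc1
F3 | step 9 | 3-[(tert-butyldimethylsilyl)oxy]-6-[(4-methoxybenzyl)oxy]-4a,5-dimethyl-3,4,4a,5,6,8a-hexahydronaphthalen-2(1H)-one (C3, C4a, C5, C6 as in 22) | COc1ccc(CO[C@H]2C=CC3CC(=O)[C@H](O[Si](C)(C)C(C)(C)C)C[C@]3(C)[C@H]2C)cc1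
F4 | step 9 | tert-butyl({6-[(4-methoxybenzyl)oxy]-4a,5-dimethyl-2-[(trimethylsilyl)oxy]-3,4,4a,5,6,8a-hexahydronaphthalen-3-yl}oxy)dimethylsilane (C3, C4a, C5, C6 as in 22) | COc1ccc(CO[C@H]2C=CC3C=C(O[Si](C)(C)C)[C@H](O[Si](C)(C)C(C)(C)C)C[C@]3(C)[C@H]2C)cc1
F5 | step 5 | 2-[(1E,7R,9E)-7-[(tert-butyldimethylsilyl)oxy]-6-hydroxy-9-methylundeca-1,9-dien-3-yn-1-yl]-6-methyl-1,3,6,2-dioxazaborocane-4,8-dione (both C6 epimers) | C[N+]12CC(=O)O[B-]1(/C=C/C#CCC(O)[C@H](O[Si](C)(C)C(C)(C)C)C/C(C)=C/C)OC(=O)C2
F6 | step 5 | 2-[(1E,7R,9E)-7-[(tert-butyldimethylsilyl)oxy]-9-methyl-6-oxoundeca-1,9-dien-3-yn-1-yl]-6-methyl-1,3,6,2-dioxazaborocane-4,8-dione | C[N+]12CC(=O)O[B-]1(/C=C/C#CCC(=O)[C@H](O[Si](C)(C)C(C)(C)C)C/C(C)=C/C)OC(=O)C2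
F7 | step 5 | 2-[(1E,7R,9E)-7-[(tert-butyldimethylsilyl)oxy]-9-methyl-6-oxoundeca-1,3,4,9-tetraen-1-yl]-6-methyl-1,3,6,2-dioxazaborocane-4,8-dione (both allene-axis epimers) | C[N+]12CC(=O)O[B-]1(/C=C/C=C=CC(=O)[C@H](O[Si](C)(C)C(C)(C)C)C/C(C)=C/C)OC(=O)C2
F8 | step 5 | 3-[(tert-butyldimethylsilyl)oxy]-4a,5-dimethyl-6-(6-methyl-4,8-dioxo-1,3,6,2-dioxazaborocan-2-yl)-4,4a,5,6-tetrahydronaphthalen-2(3H)-one (boron cis to both methyl groups; other centres as in 22) | C[N+]12CC(=O)O[B-]1([C@H]3C=CC4=CC(=O)[C@H](O[Si](C)(C)C(C)(C)C)C[C@]4(C)[C@H]3C)OC(=O)C2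
F9 | step 15 | (2R)-2-methyl-2-[(triethylsilyl)oxy]butanal | CC[C@@](C)(O[Si](CC)(CC)CC)C=O
F10 | step 17 | (1R,2S,7R,8aR)-7-[(tert-butyldimethylsilyl)oxy]-1,8a-dimethyl-6-oxo-1,2,6,7,8,8a-hexahydronaphthalen-2-yl 2-(diethoxyphosphoryl)acetate | CCOP(=O)(OCC)CC(=O)O[C@H]1C=CC2=CC(=O)[C@H](O[Si](C)(C)C(C)(C)C)C[C@]2(C)[C@H]1C
F11 | step 17 | (2E,4R)-4-methyl-4-[(triethylsilyl)oxy]hex-2-enal | CC[C@@](C)(O[Si](CC)(CC)CC)/C=C/C=O
A1 | alternative 1 | (4aR,5R,6S)-6-[(tert-butyldimethylsilyl)oxy]-4a,5-dimethyl-4,4a,5,6,7,8-hexahydronaphthalen-2(3H)-one | CC(C)(C)[Si](C)(C)O[C@H]1CCC2=CC(=O)CC[C@]2(C)[C@H]1C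
A2 | alternative 2 | (3R,6S,8aR)-3,6-bis[(tert-butyldimethylsilyl)oxy]-5,8a-dimethyl-3,4,6,7,8,8a-hexahydronaphthalen-2(1H)-one | CC(C)(C)[Si](C)(C)O[C@H]1CC[C@]2(C)CC(=O)[C@H](O[Si](C)(C)C(C)(C)C)CC2=C1C
A3 | alternative 3 | (4R,6R)-6-[(tert-butyldimethylsilyl)oxy]-4-{(2R,3S)-3-[(tert-butyldimethylsilyl)oxy]pent-4-en-2-yl}-3-ethenyl-4-methylcyclohex-2-en-1-one | C=C[C@H](O[Si](C)(C)C(C)(C)C)[C@H](C)[C@@]1(C)C[C@@H](O[Si](C)(C)C(C)(C)C)C(=O)C=C1C=C
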